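## The problem

The target is the linear B-type proanthocyanidin trimer epiafzelechin-(4β→8)-epiafzelechin-(4β→8)-4'-O-methylepigallocatechin. It consists of three flavan-3-ol units, each a chroman (ring A fused to pyran ring C) with an aryl ring B on C2, joined by two bonds from the sp3 carbon C4 of one unit to the aromatic C8 of the next. There are eight stereocentres: C2 and C3 of every unit (all 2R,3R, that is 2,3-cis) and C4 of the top and middle units (3,4-trans, 4β). Within a unit the centres can control one another (C3 can direct a trans entry at C4, and C2 and C3 can be carried as a pair), but the units are too far apart to control each other, so each needs its own source of absolute configuration. The 2,3-cis arrangement is the less stable one and must come from a stereospecific bond formation at C2, not from equilibration. The two C4–C8 bonds are doubly benzylic to phloroglucinol-type rings and break under protic or strong Lewis acid, the ten phenols oxidise easily, and of the fourteen exocyclic oxygens one is a methyl ether that must be in place before the phenols are unmasked. The feature that opens the chosen route is ring A of the top unit: O1 on C8a and C4 on C4a are neighbours, C5 next to C4a bears oxygen, and C6 and C8 are unsubstituted. This is the pattern left when a nucleophile and an electrophile add across the triple bond of a 3,5-dioxygenated benzyne. Rings A of the middle and bottom units are phloroglucinol rings with one extra carbon substituent, as in 2,4,6-trihydroxybenzaldehyde.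

## Retrosynthesis

**Unmasking.** Target 33 is traced to 32, in which all ten phenols and the C3 hydroxyls of the top and middle units are benzyl ethers and the bottom C3 hydroxyl is free. Benzyl is chosen over acid-labile groups because one hydrogenolysis removes all twelve without acid near the C4–C8 bonds, and the methyl ether is untouched.

**Bottom ring C.** In 32 the bonds O1–C2 and C4a–C4 of the bottom unit are cut, giving phenol 24 and the terminal epoxy alcohol 30 through aryl ether 31. The neighbouring cut, a cationic C4(middle)–C8(bottom) coupling, would need a leaving group at C4 of a dimer and a preformed bottom flavan with its single methyl ether already in place, which is not a bulk chemical. The chosen cut removes one ring and two stereocentres, both of which arrive ready-made in 30. The forward steps must etherify with inversion at the benzylic carbinol (erythro alcohol to 2,3-cis flavan) and close the ring 6-endo at the epoxide CH2 from the only ring carbon the tether can reach.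

**Middle ring C.** The same two bonds of the middle unit are cut in 22 (the parent of 24 through 23), giving phenol 20 and the erythro epoxy alcohol 7 through ether 21. The aryl group on the far epoxide carbon of 7 is the future ring A of the bottom unit, its O1 oxygen marked as an allyl ether. In favour of this cut: the closing carbon is benzylic to a trioxygenated ring, C4 is set by inversion of a trans-epoxide, the tether allows attack only from C4a and not C6, and 7 is the building block also used for the top unit. The forward reaction needs a Mitsunobu etherification of a hindered phenol and a Lewis acid mild enough for the existing C4–C8 bond.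

**Top unit (key disconnection).** In 18 (the parent of 20 through 19) the bonds O1–C8a and C4a–C4 are cut together, giving benzyne 16 and the threo epoxy alcohol 9. The neighbouring cut is the one used for the middle unit, phenol 10 plus 7; it is kept as the fallback. The aryne cut is preferred because oxygen acts as the nucleophile, so the ionisable C2–O bond is never broken and C2 is retained; both bonds form in one flask under base, and no Lewis acid touches the most labile epoxide. A flavan with three stereocentres is reduced to an acyclic epoxy alcohol and a six-carbon aryne released from silyl triflate 14. The forward reaction needs regioselective addition of alkoxide 15 to 16, 6-endo opening of the epoxide by the aryl anion 17 with inversion, and a medium free of proton sources.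

**The epoxy alcohols.** 9 and 7 differ only at the carbinol and come from one epoxy ketone 6: chelation-controlled reduction gives 7, and Mitsunobu inversion of 7 through ester 8 gives 9. Ketone 6 is cut at the epoxide oxygen to chalcone 5 (asymmetric nucleophilic epoxidation) and 5 at its double bond to aldehyde 3 and ketone 4 (Claisen–Schmidt condensation). Aldehyde 3 comes from 1 through 2, using the hydrogen-bonded hydroxyl to tell the three oxygens apart.

**The aryne precursor.** Silyl triflate 14 is traced through bromophenol 11 to phenol 10; the bromine marks the carbon that receives silicon by retro-Brook rearrangement (through 12 and 13).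

**The bottom building block.** Epoxy alcohol 30 is cut at the epoxide oxygen to the racemic allylic alcohol 29 (Sharpless kinetic resolution, which gives the erythro isomer needed for inversion), 29 at the carbinol–vinyl bond to aldehyde 28, and 28 through alcohol 27 and ester 26 to the commercial phenol ester 25, which already carries the methyl ether.

## Roads not taken

**Alternative 1:** The cut removes ring C of the bottom unit at three bonds, C4a–C4, C4–C3 and O1–C2. In the forward direction phenol 24 and formaldehyde A3 would give an ortho-quinone methide, which the chiral benzyloxyketene acetal A2, of the handedness that delivers the drawn C3 configuration, would trap in a hetero-Diels–Alder reaction to give the spiro orthoester A1, a 3-benzyloxychroman-2-one equivalent.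
- Merits: the C4 methylene comes from the simplest reagent, three bonds form at once, and no arene has to attack an unactivated CH2. That attack is the soft spot of step 22 of the chosen route, so in this respect Alternative 1 is better.
- Weak points: A1 has no ring B. The 3,5-bis(benzyloxy)-4-methoxyphenyl group would have to be added to the lactone-level C2 and the lactol reduced with control of the 2,3-cis relationship. C3 depends on induction from a remote acetal auxiliary, and the quinone methide can also form para to the hydroxyl.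
- Comparison: this road answers only for the last ring and offers nothing for making 24. The chosen plan sets against it a bottom unit whose aryl group and both stereocentres arrive in 30, and a key step that settles a complete unit with three stereocentres at the start of the synthesis.

**Alternative 2:** The cut is C4a–C4 of the middle unit. Phenol 20 would be etherified with A5, an epoxy alcohol that already carries the complete bottom flavan, and a Lewis acid would then close middle ring C to give A4.
- Merits: the route is convergent, and the unactivated CH2 closure of the bottom unit would be done early on a small molecule. The reaction class is known, so as a key step it is better founded than the aryne annulation.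
- Weak points: A5 needs the bottom flavan as its 8-carbaldehyde and then the whole chalcone, epoxide and reduction sequence, which adds about four steps. The Mitsunobu etherification would have to join two very large, hindered partners. The top unit is not addressed.
- Comparison: the chosen plan uses the same closure in steps 13 and 22 but with the small epoxy alcohols 7 and 30, shares 7 between two units, and keeps the new chemistry for the one unit where oxygen can act as nucleophile and the C2–O bond stays intact.

**Alternative 3:** The cut is the C8–C8a bond inside ring A of the bottom unit. The dianion of the keto ester A7, a 3-benzyloxy-5-oxohex-2-enoate chain hung on C4 of the middle unit, would cyclise onto its own ester (Claisen condensation) and aromatise to A6.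
- Merits: the arene is built under base only, with no acid near the C4–C8 bonds. A6 has two equivalent hydroxyls beside the linkage, so the later ring C annulation has no site ambiguity.
- Weak points: A7 needs a 3,4-trans bond from C4 of the upper dimer to an sp3 carbon and a chain extension. After A6 the whole of bottom ring C is still to be made, as in steps 21 and 22. The route therefore spends extra steps on an aromatic ring that 1 supplies for nothing.
- Comparison: the regiochemical advantage is real, but in the chosen plan the tether already allows closure at only one ring carbon, so the advantage gains little.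

Key step: step 9

Assumption: 3,5-bis(benzyloxy)phenol (10), 4'-(benzyloxy)acetophenone (4) and methyl 3,5-dihydroxy-4-methoxybenzoate (25) are bought as such; each is one benzylation or esterification away from phloroglucinol, 4'-hydroxyacetophenone and 4-O-methylgallic acid.

## Route

Step 1
Reactants: 1 2,4,6-trihydroxybenzaldehyde
Product: 2 2,4-bis(benzyloxy)-6-hydroxybenzaldehyde
Conditions: BnBr (2.1 equiv), K2CO3, DMF, 0 °C to rt
Reagents that add atoms: benzyl bromide BrCc1ccccc1
Why: Williamson etherification; the hydroxyl hydrogen-bonded to the formyl group is the least nucleophilic, so two equivalents of bromide should stop at the 2,4-dibenzyl ether.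

Step 2
Reactants: 2 2,4-bis(benzyloxy)-6-hydroxybenzaldehyde
Product: 3 2-(allyloxy)-4,6-bis(benzyloxy)benzaldehyde
Conditions: allyl bromide, K2CO3, DMF, 50 °C
Reagents that add atoms: allyl bromide C=CCBr
Why: Williamson etherification of the remaining chelated phenol under more forcing conditions; the allyl ether marks the oxygen that becomes O1 of the next ring and can later be removed with a zerovalent palladium catalyst, without acid and without loss of benzyl ethers.

Step 3
Reactants: 3 2-(allyloxy)-4,6-bis(benzyloxy)benzaldehyde; 4 4'-(benzyloxy)acetophenone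
Product: 5 (E)-3-[2-(allyloxy)-4,6-bis(benzyloxy)phenyl]-1-[4-(benzyloxy)phenyl]prop-2-en-1-one
Conditions: KOH, EtOH/THF, rt
Reagents that add atoms: none
Why: Claisen–Schmidt condensation; the aldehyde has no α-hydrogen and the conjugated (E)-enone is the thermodynamic product of aldol dehydration.

Step 4
Reactants: 5 (E)-chalcone
Product: 6 [4-(benzyloxy)phenyl]{(2R,3S)-3-[2-(allyloxy)-4,6-bis(benzyloxy)phenyl]oxiran-2-yl}methanone
Conditions: poly-L-leucine, urea–H2O2, DBU, THF, rt
Reagents that add atoms: urea–hydrogen peroxide NC(N)=O.OO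
Why: Juliá–Colonna epoxidation; hydroperoxide adds to the enone inside the helical polypeptide and the enolate closes to the trans-epoxide, the L-polymer being the one that gives the (2R,3S) epoxy ketone in the chalcone series.

Step 5
Reactants: 6 (2R,3S)-epoxy ketone
Product: 7 (S)-[4-(benzyloxy)phenyl]{(2S,3S)-3-[2-(allyloxy)-4,6-bis(benzyloxy)phenyl]oxiran-2-yl}methanol (erythro)
Conditions: Zn(BH4)2, Et2O, −20 °C
Reagents that add atoms: none
Why: Chelation-controlled reduction of an α,β-epoxy ketone; zinc bridges the carbonyl and epoxide oxygens and hydride enters from the face away from the oxirane ring, which should give the erythro (anti) alcohol with the (S)-carbinol.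

Step 6
Reactants: 7 erythro epoxy alcohol
Product: 9 (R)-[4-(benzyloxy)phenyl]{(2S,3S)-3-[2-(allyloxy)-4,6-bis(benzyloxy)phenyl]oxiran-2-yl}methanol (threo), via 4-nitrobenzoate ester 8 (not isolated)
Conditions: 4-nitrobenzoic acid, PPh3, DIAD, THF, 0 °C; then K2CO3, MeOH, 0 °C
Reagents that add atoms: 4-nitrobenzoic acid O=C(O)c1ccc([N+](=O)[O-])cc1
Why: Mitsunobu inversion; the carboxylate displaces the oxyphosphonium group by SN2 (the neighbouring epoxide oxygen slows ionisation of the benzylic centre) and mild methanolysis frees the threo (syn) alcohol, whose carbinol oxygen now stems from the acid.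

Step 7
Reactants: 10 3,5-bis(benzyloxy)phenol
Product: 11 2-bromo-3,5-bis(benzyloxy)phenol
Conditions: NBS, CH2Cl2, −78 °C to rt
Reagents that add atoms: N-bromosuccinimide O=C1CCC(=O)N1Br
Why: Electrophilic aromatic bromination; at low temperature the position ortho to the free hydroxyl and para to a benzyloxy group should react in preference to C4, which is flanked by two benzyloxy groups.

Step 8
Reactants: 11 2-bromo-3,5-bis(benzyloxy)phenol
Product: 14 3,5-bis(benzyloxy)-2-(trimethylsilyl)phenyl trifluoromethanesulfonate, via trimethylsilyl ether 12 (not isolated), via lithium 2-silylphenoxide 13 (not isolated)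
Conditions: HMDS, THF, 70 °C; n-BuLi, THF, −78 °C; Tf2O, −78 °C to rt
Reagents that add atoms: hexamethyldisilazane C[Si](C)(C)N[Si](C)(C)C; trifluoromethanesulfonic anhydride O=S(=O)(OS(=O)(=O)C(F)(F)F)C(F)(F)F
Why: O-silylation, bromine–lithium exchange and retro-Brook rearrangement (1,3 O-to-C silyl shift) place silicon ortho to the phenoxide, which is then triflated; this is the standard entry to ortho-silylaryl triflates.

Step 9
Reactants: 9 threo epoxy alcohol; 14 3,5-bis(benzyloxy)-2-(trimethylsilyl)phenyl trifluoromethanesulfonate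
Product: 18 (2R,3R)-4β-[2-(allyloxy)-4,6-bis(benzyloxy)phenyl]-5,7-bis(benzyloxy)-2-[4-(benzyloxy)phenyl]chroman-3-ol (2,3-cis-3,4-trans), via potassium alkoxide 15 (not isolated), via 3,5-bis(benzyloxy)benzyne 16 (not isolated), via aryl potassium adduct 17 (not isolated)
Conditions: KH, THF, 0 °C; then 14, CsF, 18-crown-6, THF, 0 °C to rt
Reagents that add atoms: none
Why: Proposed new method: KH turns 9 into alkoxide 15 without leaving a conjugate acid, fluoride strips the silyl group of 14 and loss of triflate gives benzyne 16; the alkoxide adds to the aryne carbon remote from the flanking benzyloxy group (future C8a), because that group distorts the triple bond and stabilises by induction the carbanion that develops beside it (future C4a) in 17. The aryl anion then opens the trans-epoxide at its benzylic carbon in a 6-endo-tet closure of ring C, forming C4a–C4 while the epoxide oxygen becomes the C3 alkoxide. The closest known reaction type is the aryne annulation in which an alkoxide or phenoxide adds and the aryl anion is caught by a tethered ester, ketone or Michael acceptor, together with the cyclisation of aryl anions onto tethered epoxides; capture by an epoxide within an aryne annulation has not been shown. C2 and C3 are carried unchanged from 9 (the C2–O bond is not touched, hence the threo alcohol), and the new C4 centre is set by SN2 inversion at the epoxide carbon, which turns the trans-epoxide into the 3,4-trans (4β-aryl) chromanol. Three selectivities are needed: the aryne regiochemistry, secured by the benzyloxy group next to the triple bond; 6-endo over 5-exo opening, secured by the benzylic carbon bearing a trioxygenated aryl group, whereas the other epoxide carbon is deactivated by the adjacent C2–O bond; and ring closure over protonation, secured by the absence of acetonitrile, amine or free alcohol in the flask.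

Step 10
Reactants: 18 top-unit chroman-3-ol
Product: 19 (2R,3R)-4β-[2-(allyloxy)-4,6-bis(benzyloxy)phenyl]-3,5,7-tris(benzyloxy)-2-[4-(benzyloxy)phenyl]chroman
Conditions: NaH, BnBr, n-Bu4NI (cat.), DMF, 0 °C to rt
Reagents that add atoms: benzyl bromide BrCc1ccccc1
Why: Williamson etherification of the C3 alkoxide; the hydroxyl is capped before the neighbouring phenol is freed, because an activated C3–OH could otherwise be displaced by that phenol to give a fused dihydrobenzofuran.

Step 11
Reactants: 19 allyl ether
Product: 20 2-[(2R,3R,4β)-3,5,7-tris(benzyloxy)-2-(4-benzyloxyphenyl)chroman-4-yl]-3,5-bis(benzyloxy)phenol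
Conditions: Pd(PPh3)4 (cat.), morpholine, THF, rt
Reagents that add atoms: none
Why: Tsuji–Trost deallylation; zerovalent palladium ionises the aryl allyl ether to a π-allyl complex that morpholine intercepts, and the neutral conditions leave the benzyl ethers and the C4–aryl bond alone.

Step 12
Reactants: 20 phenol; 7 erythro epoxy alcohol
Product: 21 aryl ether in which the phenol oxygen of 20 carries the (R)-[4-(benzyloxy)phenyl]{(2R,3S)-3-[2-(allyloxy)-4,6-bis(benzyloxy)phenyl]oxiran-2-yl}methyl group
Conditions: PPh3, DIAD, toluene, 0 °C to rt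
Reagents that add atoms: none
Why: Mitsunobu etherification; the phenoxide displaces the oxyphosphonium group of the erythro alcohol with inversion, giving the (R)-configured ether, that is the threo arrangement needed for a 2,3-cis middle unit, with the epoxide as a spectator as in the Mitsunobu chemistry of other 2,3-epoxy alcohols.

Step 13
Reactants: 21 epoxy aryl ether
Product: 22 upper dimer: middle unit (2R,3R)-5,7-bis(benzyloxy)-2-[4-(benzyloxy)phenyl]chroman-3-ol carrying 2-(allyloxy)-4,6-bis(benzyloxy)phenyl at C4 (4β, 3,4-trans) and the 3-O-benzylated top unit of 20 at C8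
Conditions: BF3·OEt2 (0.2 equiv), CH2Cl2, −78 °C
Reagents that add atoms: none
Why: Intramolecular Friedel–Crafts epoxy–arene cyclisation; the Lewis acid activates the epoxide, whose benzylic carbon is attacked 6-endo by the ring carbon ortho to the tethering oxygen, the only one the tether can reach. Attack anti to the epoxide oxygen sets C4 of the middle unit trans to the new C3 hydroxyl, while C2 and C3 are carried from 21.

Step 14
Reactants: 22 upper dimer with free middle 3-OH
Product: 23 3-O-benzyl ether of 22
Conditions: NaH, BnBr, n-Bu4NI (cat.), DMF, 0 °C to rt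
Reagents that add atoms: benzyl bromide BrCc1ccccc1
Why: Williamson etherification, for the same reason as in step 10.

Step 15
Reactants: 23 allyl ether
Product: 24 upper-dimer phenol (23 with the allyl group replaced by hydrogen)
Conditions: Pd(PPh3)4 (cat.), morpholine, THF, rt
Reagents that add atoms: none
Why: Tsuji–Trost deallylation as in step 11; it frees the oxygen that becomes O1 of the bottom unit.

Step 16
Reactants: 25 methyl 3,5-dihydroxy-4-methoxybenzoate
Product: 26 methyl 3,5-bis(benzyloxy)-4-methoxybenzoate
Conditions: BnBr, K2CO3, DMF, 60 °C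
Reagents that add atoms: benzyl bromide BrCc1ccccc1
Why: Williamson etherification of both phenols; the methyl ether of the target is already in place.

Step 17
Reactants: 26 methyl 3,5-bis(benzyloxy)-4-methoxybenzoate
Product: 27 [3,5-bis(benzyloxy)-4-methoxyphenyl]methanol
Conditions: LiAlH4, THF, 0 °C
Reagents that add atoms: none
Why: Hydride reduction of an aryl ester to the benzylic alcohol.

Step 18
Reactants: 27 [3,5-bis(benzyloxy)-4-methoxyphenyl]methanol
Product: 28 3,5-bis(benzyloxy)-4-methoxybenzaldehyde
Conditions: MnO2, CH2Cl2, rt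
Reagents that add atoms: none
Why: Selective oxidation of a benzylic alcohol, which stops at the aldehyde.

Step 19
Reactants: 28 3,5-bis(benzyloxy)-4-methoxybenzaldehyde
Product: 29 rac-1-[3,5-bis(benzyloxy)-4-methoxyphenyl]prop-2-en-1-ol
Conditions: vinylmagnesium bromide, THF, −78 to 0 °C
Reagents that add atoms: vinylmagnesium bromide C=C[Mg]Br
Why: Grignard addition to an aldehyde without α-hydrogen gives the racemic secondary allylic alcohol.

Step 20
Reactants: 29 racemic allylic alcohol
Product: 30 (S)-[3,5-bis(benzyloxy)-4-methoxyphenyl][(2R)-oxiran-2-yl]methanol (erythro)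
Conditions: Ti(OiPr)4, L-(+)-DIPT, TBHP (0.6 equiv), 4 Å MS, CH2Cl2, −20 °C
Reagents that add atoms: tert-butyl hydroperoxide CC(C)(C)OO
Why: Sharpless kinetic resolution; with L-(+)-DIPT the (R)-enantiomer of the allylic alcohol should be epoxidised much faster than its antipode, on the face that gives the erythro epoxy alcohol, so that oxidant for about half of the material sets both centres of 30 and leaves (S)-29 behind.

Step 21
Reactants: 24 upper-dimer phenol; 30 erythro epoxy alcohol
Product: 31 aryl ether in which the phenol oxygen of 24 carries the (R)-[3,5-bis(benzyloxy)-4-methoxyphenyl][(2R)-oxiran-2-yl]methyl group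
Conditions: PPh3, DIAD, toluene, 0 °C to rt
Reagents that add atoms: none
Why: Mitsunobu etherification with inversion at the benzylic carbinol, as in step 12; the 3,5-dialkoxy-4-methoxyphenyl group stabilises a cation less than a 4-alkoxyphenyl group, which favours clean SN2 displacement.

Step 22
Reactants: 31 glycidyl-type aryl ether
Product: 32 dodeca-O-benzyl derivative of the target with the bottom 3-hydroxyl free
Conditions: FeBr3 (cat.), AgOTf (cat.), CH2Cl2, rt
Reagents that add atoms: none
Why: Intramolecular Friedel–Crafts epoxy–arene cyclisation of an aryl glycidyl-type ether, the parent case of this reaction class; the ring carbon ortho to the ether oxygen attacks the terminal CH2 (6-endo), the internal carbon being deactivated by the adjacent C2–O bond. No new stereocentre forms, and C2 and C3 of the bottom unit come from 31.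

Step 23
Reactants: 32 dodeca-O-benzyl ether
Product: 33 epiafzelechin-(4β→8)-epiafzelechin-(4β→8)-4'-O-methylepigallocatechin (CNP0146516.1)
Conditions: H2 (1 atm), Pd(OH)2/C, THF/MeOH, rt
Reagents that add atoms: none
Why: Hydrogenolysis of ten aryl benzyl ethers and two alkyl benzyl ethers under neutral conditions; the methyl ether, the C4–C8 bonds and all stereocentres are not affected.

## Compound list

1 | 2,4,6-trihydroxybenzaldehyde | O=Cc1c(O)cc(O)cc1O | starting material
2 | 2,4-bis(benzyloxy)-6-hydroxybenzaldehyde | O=Cc1c(O)cc(OCc2ccccc2)cc1OCc1ccccc1 | intermediate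
3 | 2-(allyloxy)-4,6-bis(benzyloxy)benzaldehyde | O=Cc1c(OCC=C)cc(OCc2ccccc2)cc1OCc1ccccc1 | intermediate
4 | 4'-(benzyloxy)acetophenone | CC(=O)c1ccc(OCc2ccccc2)cc1 | starting material
5 | (E)-3-[2-(allyloxy)-4,6-bis(benzyloxy)phenyl]-1-[4-(benzyloxy)phenyl]prop-2-en-1-one | O=C(/C=C/c1c(OCC=C)cc(OCc2ccccc2)cc1OCc1ccccc1)c1ccc(OCc2ccccc2)cc1 | intermediate
6 | [4-(benzyloxy)phenyl]{(2R,3S)-3-[2-(allyloxy)-4,6-bis(benzyloxy)phenyl]oxiran-2-yl}methanone | O=C(c1ccc(OCc2ccccc2)cc1)[C@@H]1O[C@H]1c1c(OCC=C)cc(OCc2ccccc2)cc1OCc1ccccc1 | intermediate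
7 | (S)-[4-(benzyloxy)phenyl]{(2S,3S)-3-[2-(allyloxy)-4,6-bis(benzyloxy)phenyl]oxiran-2-yl}methanol (erythro) | O[C@@H](c1ccc(OCc2ccccc2)cc1)[C@@H]1O[C@H]1c1c(OCC=C)cc(OCc2ccccc2)cc1OCc1ccccc1 | intermediate
8 | (R)-[4-(benzyloxy)phenyl]{(2R,3S)-3-[2-(allyloxy)-4,6-bis(benzyloxy)phenyl]oxiran-2-yl}methyl 4-nitrobenzoate | O=C(O[C@H](c1ccc(OCc2ccccc2)cc1)[C@@H]1O[C@H]1c1c(OCC=C)cc(OCc2ccccc2)cc1OCc1ccccc1)c1ccc([N+](=O)[O-])cc1 | intermediate (not isolated)
9 | (R)-[4-(benzyloxy)phenyl]{(2S,3S)-3-[2-(allyloxy)-4,6-bis(benzyloxy)phenyl]oxiran-2-yl}methanol (threo) | O[C@H](c1ccc(OCc2ccccc2)cc1)[C@@H]1O[C@H]1c1c(OCC=C)cc(OCc2ccccc2)cc1OCc1ccccc1 | intermediate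
10 | 3,5-bis(benzyloxy)phenol | Oc1cc(OCc2ccccc2)cc(OCc2ccccc2)c1 | starting material
11 | 2-bromo-3,5-bis(benzyloxy)phenol | Oc1cc(OCc2ccccc2)cc(OCc2ccccc2)c1Br | intermediate
12 | [2-bromo-3,5-bis(benzyloxy)phenoxy]trimethylsilane | C[Si](C)(C)Oc1cc(OCc2ccccc2)cc(OCc2ccccc2)c1Br | intermediate (not isolated)
13 | lithium 3,5-bis(benzyloxy)-2-(trimethylsilyl)phenoxide | [Li+].[O-]c1cc(OCc2ccccc2)cc(OCc2ccccc2)c1[Si](C)(C)C | intermediate (not isolated)
14 | 3,5-bis(benzyloxy)-2-(trimethylsilyl)phenyl trifluoromethanesulfonate | C[Si](C)(C)c1c(OCc2ccccc2)cc(OCc2ccccc2)cc1OS(=O)(=O)C(F)(F)F | intermediate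
15 | potassium alkoxide of 9 | [K+].[O-][C@H](c1ccc(OCc2ccccc2)cc1)[C@@H]1O[C@H]1c1c(OCC=C)cc(OCc2ccccc2)cc1OCc1ccccc1 | intermediate (not isolated)
16 | 3,5-bis(benzyloxy)benzyne (1,2-didehydro-3,5-bis(benzyloxy)benzene) | C1#CC(OCc2ccccc2)=CC(OCc2ccccc2)=C1 | intermediate (not isolated)
17 | aryl potassium adduct of 15 and 16: potassium 2,4-bis(benzyloxy)-6-{(R)-[4-(benzyloxy)phenyl][(2R,3S)-3-(2-allyloxy-4,6-dibenzyloxyphenyl)oxiran-2-yl]methoxy}benzen-1-ide | [K+].[c-]1c(OCc2ccccc2)cc(OCc2ccccc2)cc1O[C@H](c1ccc(OCc2ccccc2)cc1)[C@@H]1O[C@H]1c1c(OCC=C)cc(OCc2ccccc2)cc1OCc1ccccc1 | intermediate (not isolated)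
18 | (2R,3R)-4β-[2-(allyloxy)-4,6-bis(benzyloxy)phenyl]-5,7-bis(benzyloxy)-2-[4-(benzyloxy)phenyl]chroman-3-ol (2,3-cis-3,4-trans) | C=CCOc1cc(OCc7ccccc7)cc(OCc7ccccc7)c1[C@H]5c6c(OCc7ccccc7)cc(OCc7ccccc7)cc6O[C@H](c6ccc(OCc7ccccc7)cc6)[C@@H]5O | intermediate
19 | (2R,3R)-4β-[2-(allyloxy)-4,6-bis(benzyloxy)phenyl]-3,5,7-tris(benzyloxy)-2-[4-(benzyloxy)phenyl]chroman | C=CCOc1cc(OCc7ccccc7)cc(OCc7ccccc7)c1[C@H]5c6c(OCc7ccccc7)cc(OCc7ccccc7)cc6O[C@H](c6ccc(OCc7ccccc7)cc6)[C@@H]5OCc7ccccc7 | intermediate
20 | 2-[(2R,3R,4β)-3,5,7-tris(benzyloxy)-2-(4-benzyloxyphenyl)chroman-4-yl]-3,5-bis(benzyloxy)phenol | Oc1cc(OCc7ccccc7)cc(OCc7ccccc7)c1[C@H]5c6c(OCc7ccccc7)cc(OCc7ccccc7)cc6O[C@H](c6ccc(OCc7ccccc7)cc6)[C@@H]5OCc7ccccc7 | intermediate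
21 | ether of phenol 20 with the (R)-[4-(benzyloxy)phenyl]{(2R,3S)-3-[2-(allyloxy)-4,6-bis(benzyloxy)phenyl]oxiran-2-yl}methyl group | O(c1cc(OCc7ccccc7)cc(OCc7ccccc7)c1[C@H]5c6c(OCc7ccccc7)cc(OCc7ccccc7)cc6O[C@H](c6ccc(OCc7ccccc7)cc6)[C@@H]5OCc7ccccc7)[C@H](c4ccc(OCc7ccccc7)cc4)[C@@H]3O[C@H]3c2c(OCC=C)cc(OCc7ccccc7)cc2OCc7ccccc7 | intermediate
22 | upper dimer: (2R,3R)-4β-[2-(allyloxy)-4,6-bis(benzyloxy)phenyl]-5,7-bis(benzyloxy)-2-[4-(benzyloxy)phenyl]chroman-3-ol bearing at C8 the (2R,3R,4β)-3,5,7-tris(benzyloxy)-2-(4-benzyloxyphenyl)chroman-4-yl group | C=CCOc1cc(OCc7ccccc7)cc(OCc7ccccc7)c1[C@H]3c4c(OCc7ccccc7)cc(OCc7ccccc7)c([C@H]5c6c(OCc7ccccc7)cc(OCc7ccccc7)cc6O[C@H](c6ccc(OCc7ccccc7)cc6)[C@@H]5OCc7ccccc7)c4O[C@H](c4ccc(OCc7ccccc7)cc4)[C@@H]3O | intermediate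
23 | 3-O-benzyl ether of 22 | C=CCOc1cc(OCc7ccccc7)cc(OCc7ccccc7)c1[C@H]3c4c(OCc7ccccc7)cc(OCc7ccccc7)c([C@H]5c6c(OCc7ccccc7)cc(OCc7ccccc7)cc6O[C@H](c6ccc(OCc7ccccc7)cc6)[C@@H]5OCc7ccccc7)c4O[C@H](c4ccc(OCc7ccccc7)cc4)[C@@H]3OCc7ccccc7 | intermediate
24 | upper-dimer phenol: 23 with hydroxyl in place of allyloxy | Oc1cc(OCc7ccccc7)cc(OCc7ccccc7)c1[C@H]3c4c(OCc7ccccc7)cc(OCc7ccccc7)c([C@H]5c6c(OCc7ccccc7)cc(OCc7ccccc7)cc6O[C@H](c6ccc(OCc7ccccc7)cc6)[C@@H]5OCc7ccccc7)c4O[C@H](c4ccc(OCc7ccccc7)cc4)[C@@H]3OCc7ccccc7 | intermediate
25 | methyl 3,5-dihydroxy-4-methoxybenzoate | COC(=O)c1cc(O)c(OC)c(O)c1 | starting material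
26 | methyl 3,5-bis(benzyloxy)-4-methoxybenzoate | COC(=O)c1cc(OCc2ccccc2)c(OC)c(OCc2ccccc2)c1 | intermediate
27 | [3,5-bis(benzyloxy)-4-methoxyphenyl]methanol | OCc1cc(OCc2ccccc2)c(OC)c(OCc2ccccc2)c1 | intermediate
28 | 3,5-bis(benzyloxy)-4-methoxybenzaldehyde | O=Cc1cc(OCc2ccccc2)c(OC)c(OCc2ccccc2)c1 | intermediate
29 | rac-1-[3,5-bis(benzyloxy)-4-methoxyphenyl]prop-2-en-1-ol | OC(C=C)c1cc(OCc2ccccc2)c(OC)c(OCc2ccccc2)c1 | intermediate
30 | (S)-[3,5-bis(benzyloxy)-4-methoxyphenyl][(2R)-oxiran-2-yl]methanol (erythro) | O[C@@H](c1cc(OCc2ccccc2)c(OC)c(OCc2ccccc2)c1)[C@H]1CO1 | intermediate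
31 | ether of phenol 24 with the (R)-[3,5-bis(benzyloxy)-4-methoxyphenyl][(2R)-oxiran-2-yl]methyl group | O(c1cc(OCc7ccccc7)cc(OCc7ccccc7)c1[C@H]3c4c(OCc7ccccc7)cc(OCc7ccccc7)c([C@H]5c6c(OCc7ccccc7)cc(OCc7ccccc7)cc6O[C@H](c6ccc(OCc7ccccc7)cc6)[C@@H]5OCc7ccccc7)c4O[C@H](c4ccc(OCc7ccccc7)cc4)[C@@H]3OCc7ccccc7)[C@H](c1cc(OCc7ccccc7)c(OC)c(OCc7ccccc7)c1)[C@H]2CO2 | intermediate
32 | dodeca-O-benzyl target: all ten phenols and the C3 hydroxyls of the top and middle units benzylated, bottom 3-hydroxyl free; all units (2R,3R), both linkages 4β→8 | COc1c(OCc7ccccc7)cc([C@H]2Oc3c(c(OCc7ccccc7)cc(OCc7ccccc7)c3[C@H]3c4c(OCc7ccccc7)cc(OCc7ccccc7)c([C@H]5c6c(OCc7ccccc7)cc(OCc7ccccc7)cc6O[C@H](c6ccc(OCc7ccccc7)cc6)[C@@H]5OCc7ccccc7)c4O[C@H](c4ccc(OCc7ccccc7)cc4)[C@@H]3OCc7ccccc7)C[C@H]2O)cc1OCc7ccccc7 | intermediate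
33 | epiafzelechin-(4β→8)-epiafzelechin-(4β→8)-4'-O-methylepigallocatechin (CNP0146516.1) | COc1c(O)cc([C@H]2Oc3c(c(O)cc(O)c3[C@H]3c4c(O)cc(O)c([C@H]5c6c(O)cc(O)cc6O[C@H](c6ccc(O)cc6)[C@@H]5O)c4O[C@H](c4ccc(O)cc4)[C@@H]3O)C[C@H]2O)cc1O | target

## Count and risks

Total step count: 23. Longest linear sequence: 16 steps (steps 1 to 6, 9 to 15 and 21 to 23, from 1 to 33).

**Step 9 (key step, proposed new method).** What may go wrong:
- protonation of the aryl anion 17 before it reaches the epoxide;
- transfer of the silyl or triflyl group of 14 to alkoxide 15 in place of aryne release;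
- Payne migration of the epoxide within 15;
- opening of the epoxide at the wrong carbon (5-exo).

Fallback with known chemistry: Mitsunobu etherification of phenol 10 with the erythro alcohol 7 (PPh3, DIAD), where inversion gives the C2 configuration that 9 carries, would give the 3,5-bis(benzyloxy)phenyl ether F1. BF3·OEt2 at −78 °C would then close ring C by the epoxy–arene cyclisation of step 13; the two ortho carbons of the symmetric ring are equivalent. The fallback sets out from 10 and 7 and returns to the route at 18.

**Step 12.** What may go wrong: steric retardation of the SN2 displacement between a hindered phenol and a hindered carbinol, so that ionisation of the 4-benzyloxybenzylic oxyphosphonium ion, with loss of configuration or elimination, takes over. Fallback with the bonds made in the opposite order: a catalytic Lewis acid would let the ring carbon ortho to the free hydroxyl of 20 open the epoxide of 7 at its benzylic carbon (intermolecular Friedel–Crafts alkylation with inversion), giving the phenol diol F2. An intramolecular Mitsunobu etherification would then close O1–C2 with inversion at the benzylic carbinol. The fallback sets out from 20 and 7 and returns at 22.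

**Step 22.** What may go wrong: opening of the epoxide at the internal carbon (5-exo), or acid-induced cleavage of the C4–C8 bonds before the unactivated CH2 is attacked. Fallback that leaves only one electrophilic carbon:
- MgI2 would open the epoxide of 31 at the terminal carbon to the iodohydrin F3;
- pivaloyl chloride and pyridine would cap its carbinol as the pivalate F4, so that the epoxide cannot re-form;
- AgOTf with a hindered pyridine base would ionise the iodide, the neighbouring ester would guide attack to the primary carbon, and the arene would be alkylated 6-exo to give the flavan pivalate F5;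
- i-Bu2AlH would remove the ester.

The fallback sets out from 31 and returns at 32.

**Step 4.** What may go wrong: slow and poorly enantioselective oxygen transfer to a hindered, electron-rich enone. Fallback in which a metal-bound hydroxyl directs the oxidant: Luche reduction of 5 (NaBH4, CeCl3·7H2O, MeOH) would give the racemic allylic alcohol F6. Sharpless kinetic resolution with Ti(OiPr)4, L-(+)-DIPT and TBHP would epoxidise its (R)-enantiomer to the erythro epoxy alcohol. The fallback sets out from 5 and returns at 7, bypassing 6.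

**Step 6.** What may go wrong: ionisation at the benzylic carbinol during the Mitsunobu step, or migration of the epoxide (Payne rearrangement) during methanolysis. Fallback without a substitution at carbon: reagent-controlled Corey–Bakshi–Shibata reduction of ketone 6 with the oxazaborolidine enantiomer that delivers the (R)-carbinol, and catecholborane as the hydride source, overriding the erythro preference of the substrate. The fallback sets out from 6 and returns at 9, and makes no new compound.

## Further compounds

F1 | step 9 | 3,5-bis(benzyloxy)phenyl (R)-[4-(benzyloxy)phenyl]{(2R,3S)-3-[2-(allyloxy)-4,6-bis(benzyloxy)phenyl]oxiran-2-yl}methyl ether | O(c1cc(OCc2ccccc2)cc(OCc2ccccc2)c1)[C@H](c1ccc(OCc2ccccc2)cc1)[C@@H]1O[C@H]1c1c(OCC=C)cc(OCc2ccccc2)cc1OCc1ccccc1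
F2 | step 12 | phenol diol: 20 alkylated at the ring carbon ortho to its hydroxyl by the opened epoxide of 7 (1-aryl-1-[2-(allyloxy)-4,6-bis(benzyloxy)phenyl]-3-[4-(benzyloxy)phenyl]propane-2,3-diol) | C=CCOc1cc(OCc7ccccc7)cc(OCc7ccccc7)c1[C@@H](c4c(OCc7ccccc7)cc(OCc7ccccc7)c([C@H]5c6c(OCc7ccccc7)cc(OCc7ccccc7)cc6O[C@H](c6ccc(OCc7ccccc7)cc6)[C@@H]5OCc7ccccc7)c4O)[C@@H](O)[C@@H](O)c4ccc(OCc7ccccc7)cc4
F3 | step 22 | iodohydrin from 31 (epoxide opened to CH(OH)–CH2I) | O(c1cc(OCc7ccccc7)cc(OCc7ccccc7)c1[C@H]3c4c(OCc7ccccc7)cc(OCc7ccccc7)c([C@H]5c6c(OCc7ccccc7)cc(OCc7ccccc7)cc6O[C@H](c6ccc(OCc7ccccc7)cc6)[C@@H]5OCc7ccccc7)c4O[C@H](c4ccc(OCc7ccccc7)cc4)[C@@H]3OCc7ccccc7)[C@H](c1cc(OCc7ccccc7)c(OC)c(OCc7ccccc7)c1)[C@H](O)CI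
F4 | step 22 | pivalate of iodohydrin F3 | O(c1cc(OCc7ccccc7)cc(OCc7ccccc7)c1[C@H]3c4c(OCc7ccccc7)cc(OCc7ccccc7)c([C@H]5c6c(OCc7ccccc7)cc(OCc7ccccc7)cc6O[C@H](c6ccc(OCc7ccccc7)cc6)[C@@H]5OCc7ccccc7)c4O[C@H](c4ccc(OCc7ccccc7)cc4)[C@@H]3OCc7ccccc7)[C@H](c1cc(OCc7ccccc7)c(OC)c(OCc7ccccc7)c1)[C@H](OC(=O)C(C)(C)C)CI
F5 | step 22 | 3-O-pivaloyl derivative of 32 (bottom unit) | COc1c(OCc7ccccc7)cc([C@H]2Oc3c(c(OCc7ccccc7)cc(OCc7ccccc7)c3[C@H]3c4c(OCc7ccccc7)cc(OCc7ccccc7)c([C@H]5c6c(OCc7ccccc7)cc(OCc7ccccc7)cc6O[C@H](c6ccc(OCc7ccccc7)cc6)[C@@H]5OCc7ccccc7)c4O[C@H](c4ccc(OCc7ccccc7)cc4)[C@@H]3OCc7ccccc7)C[C@H]2OC(=O)C(C)(C)C)cc1OCc7ccccc7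
F6 | step 4 | rac-(E)-3-[2-(allyloxy)-4,6-bis(benzyloxy)phenyl]-1-[4-(benzyloxy)phenyl]prop-2-en-1-ol | OC(/C=C/c1c(OCC=C)cc(OCc2ccccc2)cc1OCc1ccccc1)c1ccc(OCc2ccccc2)cc1
F0 | step 6 | none | none
A1 | alternative 1 | trimer skeleton with the bottom unit as a 3-benzyloxychroman-2-one spiro orthoester of anti-pentane-2,4-diol | CC1CC(C)OC2(O1)Oc3c(c(OCc7ccccc7)cc(OCc7ccccc7)c3[C@H]3c4c(OCc7ccccc7)cc(OCc7ccccc7)c([C@H]5c6c(OCc7ccccc7)cc(OCc7ccccc7)cc6O[C@H](c6ccc(OCc7ccccc7)cc6)[C@@H]5OCc7ccccc7)c4O[C@H](c4ccc(OCc7ccccc7)cc4)[C@@H]3OCc7ccccc7)C[C@H]2OCc7ccccc7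
A2 | alternative 1 | trans-2-[(benzyloxy)methylidene]-4,6-dimethyl-1,3-dioxane (chiral benzyloxyketene acetal, one enantiomer; the auxiliary is drawn without stereodescriptors here and in A1) | CC1CC(C)OC(=COCc2ccccc2)O1
A3 | alternative 1 | formaldehyde | C=O
A4 | alternative 2 | benzyl-protected target with the middle-unit 3-hydroxyl free | COc1c(OCc7ccccc7)cc([C@H]2Oc3c(c(OCc7ccccc7)cc(OCc7ccccc7)c3[C@H]3c4c(OCc7ccccc7)cc(OCc7ccccc7)c([C@H]5c6c(OCc7ccccc7)cc(OCc7ccccc7)cc6O[C@H](c6ccc(OCc7ccccc7)cc6)[C@@H]5OCc7ccccc7)c4O[C@H](c4ccc(OCc7ccccc7)cc4)[C@@H]3O)C[C@H]2OCc7ccccc7)cc1OCc7ccccc7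
A5 | alternative 2 | erythro epoxy alcohol carrying the bottom flavan: (S)-[4-(benzyloxy)phenyl][(2S,3S)-3-{(2R,3R)-3,5,7-tris(benzyloxy)-2-[3,5-bis(benzyloxy)-4-methoxyphenyl]chroman-8-yl}oxiran-2-yl]methanol | COc1c(OCc7ccccc7)cc([C@H]2Oc3c(c(OCc7ccccc7)cc(OCc7ccccc7)c3[C@@H]3O[C@H]3[C@@H](O)c3ccc(OCc7ccccc7)cc3)C[C@H]2OCc7ccccc7)cc1OCc7ccccc7
A6 | alternative 3 | upper dimer bonded at the lower C4 to a 4-benzyloxy-2,6-dihydroxyphenyl ring | Oc1cc(OCc7ccccc7)cc(O)c1[C@H]3c4c(OCc7ccccc7)cc(OCc7ccccc7)c([C@H]5c6c(OCc7ccccc7)cc(OCc7ccccc7)cc6O[C@H](c6ccc(OCc7ccccc7)cc6)[C@@H]5OCc7ccccc7)c4O[C@H](c4ccc(OCc7ccccc7)cc4)[C@@H]3OCc7ccccc7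
A7 | alternative 3 | methyl (E)-3-(benzyloxy)-5-oxohex-2-enoate attached through C6 to C4 (4β) of the middle unit of the upper dimer | COC(=O)/C=C(/OCc7ccccc7)CC(=O)C[C@H]3c4c(OCc7ccccc7)cc(OCc7ccccc7)c([C@H]5c6c(OCc7ccccc7)cc(OCc7ccccc7)cc6O[C@H](c6ccc(OCc7ccccc7)cc6)[C@@H]5OCc7ccccc7)c4O[C@H](c4ccc(OCc7ccccc7)cc4)[C@@H]3OCc7ccccc7
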